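**Strategy.** Everything rests on disconnecting the C11–O bond of the C9/C11 syn-1,3-diol: C11 is treated as an allylic carbinol whose oxygen arrives from C13 of a C11=C12 alkene. In one operation Re2O7 shifts that oxygen from C13 to C11 by reversible allylic transposition while benzaldehyde dimethyl acetal ties the C9 and C11 oxygens into an all-equatorial 2-phenyl-1,3-dioxane ring (O–C9–C10–C11–O–CHPh), so the single C9 stereocentre fixes C11 and a vinyl handle for the alkyl tail is exposed. The precursor is the C7–C13 (2E,5R)-hept-2-ene-1,5-diol with C7 as a TBDPS ether. The δ-lactone ring (O, C1–C5) is closed last by ring-closing metathesis.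

Key step: step 5

**Remarks on the chemistry.**
- The target is read as (5S,7R,9R,11R), all four C–O bonds syn; numbering runs from the lactone carbonyl C1 to C26.
- In the cross-metathesis of step 6 the vinyl CH2 (the carbon that carried oxygen before the transposition) leaves as ethene. C13–C26 of the target therefore come from 1-pentadecene, and only C12 of the vinyl group is kept.
- CIP descriptors of untouched centres change along the route because neighbouring groups change priority; no centre is inverted after it is set.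
- Both antipodes of B-allyldiisopinocampheylborane are taken as commercial pentane solutions. The (−)-reagent [(+)-α-pinene series] is assumed to add to the Si face and the (+)-reagent to the Re face of an aldehyde.

**Route**

Step 1
Reactants: 1 propane-1,3-diol
Product: 2 3-(tert-butyldiphenylsilyloxy)propan-1-ol
Conditions: TBDPSCl (1 equiv), imidazole, 1 (3 equiv), THF, 0 °C → rt
Reagents that add atoms: tert-butyl(chloro)diphenylsilane, CC(C)(C)[Si](Cl)(c1ccccc1)c1ccccc1
Why: Imidazole-promoted O-silylation of an excess of the symmetrical diol with the bulky silyl chloride should stop at the mono-ether, and no stereocentre is involved.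

Step 2
Reactants: 2 3-(tert-butyldiphenylsilyloxy)propan-1-ol
Product: 3 3-(tert-butyldiphenylsilyloxy)propanal
Conditions: Dess–Martin periodinane, NaHCO3, CH2Cl2, 0 °C → rt
Reagents that add atoms: none
Why: Dess–Martin oxidation takes a primary alcohol to the aldehyde without over-oxidation and leaves the silyl ether untouched.

Step 3
Reactants: 3 3-(tert-butyldiphenylsilyloxy)propanal
Product: 5 (3R)-1-(tert-butyldiphenylsilyloxy)hex-5-en-3-ol, via borinate ester 4 (not isolated)
Conditions: (+)-Ipc2B(allyl), Et2O, −78 °C; then NaOH, H2O2, 0 °C → rt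
Reagents that add atoms: (+)-B-allyldiisopinocampheylborane [(−)-α-pinene series], C=CCB([C@H]1C[C@H]2C[C@@H]([C@@H]1C)C2(C)C)[C@H]1C[C@H]2C[C@@H]([C@@H]1C)C2(C)C
Why: Brown allylboration through a chair Zimmerman–Traxler transition state should deliver allyl to the Re face of the aldehyde under reagent control, which sets C9 as R, and the oxidative work-up cleaves the borinate.

Step 4
Reactants: 5 (3R)-1-(tert-butyldiphenylsilyloxy)hex-5-en-3-ol; 6 (Z)-but-2-ene-1,4-diol
Product: 7 (2E,5R)-7-(tert-butyldiphenylsilyloxy)hept-2-ene-1,5-diol (mainly E; the geometry is of no consequence)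
Conditions: 6 (4 equiv), second-generation Grubbs catalyst (H2IMes)(PCy3)Cl2Ru=CHPh (3 mol%), CH2Cl2, 40 °C
Reagents that add atoms: (Z)-but-2-ene-1,4-diol (compound 6), OC/C=C\CO
Why: Olefin cross-metathesis of the terminal alkene with an excess of the symmetrical internal diol should give the primary allylic alcohol while the C9 carbinol is untouched.

Step 5
Reactants: 7 (2E,5R)-7-(tert-butyldiphenylsilyloxy)hept-2-ene-1,5-diol; 8 benzaldehyde dimethyl acetal
Product: 10 (2S,4S,6S)-4-ethenyl-2-phenyl-6-[2-(tert-butyldiphenylsilyloxy)ethyl]-1,3-dioxane (2,4,6-cis), via transposed hept-1-ene-3,5-diol 9 (not isolated)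
Conditions: Re2O7 (3 mol%), 8 (2 equiv), CH2Cl2, 0 °C → rt; then Et3N
Reagents that add atoms: benzaldehyde dimethyl acetal (compound 8), COC(OC)c1ccccc1
Why: Re2O7 (heptavalent rhenium) esterifies the primary allylic alcohol to an allyl perrhenate that relays oxygen from C13 to C11 through a reversible chair-like [3,3]-sigmatropic shift, giving diol 9 as both C11 epimers, and the same acidic rhenium species catalyses acetal exchange with 8. The closest known reaction type is the Re2O7-catalysed 1,3-transposition of allylic alcohols with in situ capture of the resulting 1,3-diol as a benzylidene acetal. The dioxane ring closes by O–C bond formation at the acetal carbon, the second hydroxyl adding to the oxocarbenium ion of the mixed methyl acetal in a 6-endo-trig mode. C11 and the acetal carbon are set under thermodynamic control by the fixed C9 centre, because transposition, ionisation and acetal exchange are all reversible and should drain both C11 epimers and both alkene isomers into the chair with phenyl, vinyl and the silyloxyethyl chain all equatorial. The step needs regioselectivity for the secondary (C11) over the primary (C13) oxygen position and chemoselectivity among three oxygens: only the transposed isomer offers a 1,3-diol for a six-membered acetal, the homoallylic C9–OH cannot transpose, and the acid-stable TBDPS ether keeps the C7 oxygen out of a competing C7/C9 acetal.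

Step 6
Reactants: 10 (2S,4S,6S)-4-ethenyl-2-phenyl-6-[2-(tert-butyldiphenylsilyloxy)ethyl]-1,3-dioxane; 11 1-pentadecene
Product: 12 (2S,4S,6S)-4-[(E)-pentadec-1-enyl]-2-phenyl-6-[2-(tert-butyldiphenylsilyloxy)ethyl]-1,3-dioxane (E/Z mixture, E drawn)
Conditions: 11 (4 equiv), second-generation Grubbs catalyst (H2IMes)(PCy3)Cl2Ru=CHPh (5 mol%), CH2Cl2, 40 °C
Reagents that add atoms: 1-pentadecene (compound 11), C=CCCCCCCCCCCCCC
Why: Olefin cross-metathesis with an excess of the unhindered terminal alkene should exchange the vinyl CH2 for the C13–C26 chain with loss of ethene, and no stereocentre is touched.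

Step 7
Reactants: 12 (2S,4S,6S)-4-[(E)-pentadec-1-enyl]-2-phenyl-6-[2-(tert-butyldiphenylsilyloxy)ethyl]-1,3-dioxane
Product: 13 (2R,4R,6S)-4-pentadecyl-2-phenyl-6-[2-(tert-butyldiphenylsilyloxy)ethyl]-1,3-dioxane
Conditions: H2 (1 atm), 5% Pd/C, Et3N (cat.), EtOAc, rt
Reagents that add atoms: none
Why: Heterogeneous catalytic hydrogenation saturates the disubstituted alkene, and the amine-moderated catalyst in an aprotic solvent should spare the benzylidene acetal from hydrogenolysis.

Step 8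
Reactants: 13 (2R,4R,6S)-4-pentadecyl-2-phenyl-6-[2-(tert-butyldiphenylsilyloxy)ethyl]-1,3-dioxane
Product: 14 2-[(2R,4S,6R)-6-pentadecyl-2-phenyl-1,3-dioxan-4-yl]ethan-1-ol
Conditions: Bu4NF, THF, 0 °C → rt
Reagents that add atoms: none
Why: Fluoride-mediated desilylation is driven by the strong Si–F bond, and the acetal is inert to the basic fluoride.

Step 9
Reactants: 14 2-[(2R,4S,6R)-6-pentadecyl-2-phenyl-1,3-dioxan-4-yl]ethan-1-ol
Product: 15 2-[(2R,4R,6R)-6-pentadecyl-2-phenyl-1,3-dioxan-4-yl]acetaldehyde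
Conditions: Dess–Martin periodinane, NaHCO3, CH2Cl2, 0 °C → rt; used crude
Reagents that add atoms: none
Why: Buffered Dess–Martin oxidation should give the β-oxygenated aldehyde without acetal loss or β-elimination.

Step 10
Reactants: 15 2-[(2R,4R,6R)-6-pentadecyl-2-phenyl-1,3-dioxan-4-yl]acetaldehyde
Product: 17 (2S)-1-[(2R,4S,6R)-6-pentadecyl-2-phenyl-1,3-dioxan-4-yl]pent-4-en-2-ol, via borinate ester 16 (not isolated)
Conditions: (−)-Ipc2B(allyl), Et2O, −78 °C; then NaOH, H2O2, 0 °C → rt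
Reagents that add atoms: (−)-B-allyldiisopinocampheylborane [(+)-α-pinene series], C=CCB([C@@H]1C[C@@H]2C[C@H]([C@H]1C)C2(C)C)[C@@H]1C[C@@H]2C[C@H]([C@H]1C)C2(C)C
Why: Brown allylboration with the antipodal reagent should add allyl to the Si face through the closed chair transition state, overriding the weak bias of the β-oxygenated aldehyde and setting C7 syn to C9 (S in 17, R in the target after the priority change).

Step 11
Reactants: 17 (2S)-1-[(2R,4S,6R)-6-pentadecyl-2-phenyl-1,3-dioxan-4-yl]pent-4-en-2-ol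
Product: 18 (2R,4R,6R)-4-[(2S)-2-(tert-butyldimethylsilyloxy)pent-4-enyl]-6-pentadecyl-2-phenyl-1,3-dioxane
Conditions: TBSCl, imidazole, DMF, rt
Reagents that add atoms: tert-butyl(chloro)dimethylsilane, CC(C)(C)[Si](C)(C)Cl
Why: Imidazole-promoted silylation masks the C7 hydroxyl so that only the C5 hydroxyl can later be acylated, and the TBS ether can be removed together with the acetal at the end.

Step 12
Reactants: 18 (2R,4R,6R)-4-[(2S)-2-(tert-butyldimethylsilyloxy)pent-4-enyl]-6-pentadecyl-2-phenyl-1,3-dioxane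
Product: 20 (3R)-3-(tert-butyldimethylsilyloxy)-4-[(2R,4R,6R)-6-pentadecyl-2-phenyl-1,3-dioxan-4-yl]butanal, via ozonide 19 (not isolated)
Conditions: O3, CH2Cl2, −78 °C (Sudan red 7B end point); then PPh3, −78 °C → rt; used crude
Reagents that add atoms: ozone, [O-][O+]=O
Why: Ozonolysis with reductive work-up cleaves the terminal alkene to the C5 aldehyde, and titration to the indicator end point at low temperature should keep ozone away from the acetal C–H bond.

Step 13
Reactants: 20 (3R)-3-(tert-butyldimethylsilyloxy)-4-[(2R,4R,6R)-6-pentadecyl-2-phenyl-1,3-dioxan-4-yl]butanal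
Product: 22 (4S,6S)-6-(tert-butyldimethylsilyloxy)-7-[(2R,4R,6R)-6-pentadecyl-2-phenyl-1,3-dioxan-4-yl]hept-1-en-4-ol, via borinate ester 21 (not isolated)
Conditions: (−)-Ipc2B(allyl), Et2O, −78 °C; then NaOH, H2O2, 0 °C → rt
Reagents that add atoms: (−)-B-allyldiisopinocampheylborane [(+)-α-pinene series], C=CCB([C@@H]1C[C@@H]2C[C@H]([C@H]1C)C2(C)C)[C@@H]1C[C@@H]2C[C@H]([C@H]1C)C2(C)C
Why: A second Brown allylboration with the same antipode should again attack the Si face under reagent control and set C5 as S, syn to C7.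

Step 14
Reactants: 22 (4S,6S)-6-(tert-butyldimethylsilyloxy)-7-[(2R,4R,6R)-6-pentadecyl-2-phenyl-1,3-dioxan-4-yl]hept-1-en-4-ol
Product: 23 (4S,6R)-6-(tert-butyldimethylsilyloxy)-7-[(2R,4R,6R)-6-pentadecyl-2-phenyl-1,3-dioxan-4-yl]hept-1-en-4-yl prop-2-enoate
Conditions: acryloyl chloride, Et3N, DMAP (cat.), CH2Cl2, 0 °C
Reagents that add atoms: acryloyl chloride, C=CC(=O)Cl
Why: DMAP-catalysed O-acylation esterifies the only free hydroxyl, supplying C1 and C2 without touching any stereocentre.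

Step 15
Reactants: 23 (4S,6R)-6-(tert-butyldimethylsilyloxy)-7-[(2R,4R,6R)-6-pentadecyl-2-phenyl-1,3-dioxan-4-yl]hept-1-en-4-yl prop-2-enoate
Product: 24 (6S)-6-[(2R)-2-(tert-butyldimethylsilyloxy)-3-[(2R,4R,6R)-6-pentadecyl-2-phenyl-1,3-dioxan-4-yl]propyl]-5,6-dihydro-2H-pyran-2-one
Conditions: second-generation Grubbs catalyst (H2IMes)(PCy3)Cl2Ru=CHPh (5 mol%), CH2Cl2 (2 mM), 40 °C
Reagents that add atoms: none
Why: Ring-closing metathesis between the allyl terminus and the acrylate should close the six-membered unsaturated lactone with loss of ethene, the ring allowing only the Z alkene at C2=C3.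

Step 16
Reactants: 24 (6S)-6-[(2R)-2-(tert-butyldimethylsilyloxy)-3-[(2R,4R,6R)-6-pentadecyl-2-phenyl-1,3-dioxan-4-yl]propyl]-5,6-dihydro-2H-pyran-2-one
Product: 25 (6S)-6-[(2R,4R,6R)-2,4,6-trihydroxyhenicosyl]-5,6-dihydro-2H-pyran-2-one
Conditions: 2 M aq. HCl, THF, rt
Reagents that add atoms: none
Why: Aqueous acid hydrolysis should remove the benzylidene acetal and the TBS ether in one operation while the conjugated δ-lactone, which is stable to acid, stays closed.

**Compound list**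

1 | propane-1,3-diol | OCCCO | starting material
2 | 3-(tert-butyldiphenylsilyloxy)propan-1-ol | OCCCO[Si](c1ccccc1)(c1ccccc1)C(C)(C)C | intermediate
3 | 3-(tert-butyldiphenylsilyloxy)propanal | O=CCCO[Si](c1ccccc1)(c1ccccc1)C(C)(C)C | intermediate
4 | (3R)-1-(tert-butyldiphenylsilyloxy)hex-5-en-3-yl diisopinocampheylborinate, (−)-α-pinene series (formed in the flask, not isolated) | C=CC[C@H](CCO[Si](c1ccccc1)(c1ccccc1)C(C)(C)C)OB([C@H]1C[C@H]2C[C@@H]([C@@H]1C)C2(C)C)[C@H]1C[C@H]2C[C@@H]([C@@H]1C)C2(C)C | intermediate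
5 | (3R)-1-(tert-butyldiphenylsilyloxy)hex-5-en-3-ol | C=CC[C@@H](O)CCO[Si](c1ccccc1)(c1ccccc1)C(C)(C)C | intermediate
6 | (Z)-but-2-ene-1,4-diol | OC/C=C\CO | starting material
7 | (2E,5R)-7-(tert-butyldiphenylsilyloxy)hept-2-ene-1,5-diol | OC/C=C/C[C@@H](O)CCO[Si](c1ccccc1)(c1ccccc1)C(C)(C)C | intermediate
8 | benzaldehyde dimethyl acetal | COC(OC)c1ccccc1 | starting material
9 | (5S)-7-(tert-butyldiphenylsilyloxy)hept-1-ene-3,5-diol, both C3 (= C11) epimers, C3 left unspecified (formed in the flask, not isolated) | C=CC(O)C[C@@H](O)CCO[Si](c1ccccc1)(c1ccccc1)C(C)(C)C | intermediate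
10 | (2S,4S,6S)-4-ethenyl-2-phenyl-6-[2-(tert-butyldiphenylsilyloxy)ethyl]-1,3-dioxane, 2,4,6-cis | C=C[C@@H]1C[C@H](CCO[Si](c2ccccc2)(c2ccccc2)C(C)(C)C)O[C@H](c2ccccc2)O1 | intermediate
11 | 1-pentadecene | C=CCCCCCCCCCCCCC | starting material
12 | (2S,4S,6S)-4-[(E)-pentadec-1-enyl]-2-phenyl-6-[2-(tert-butyldiphenylsilyloxy)ethyl]-1,3-dioxane (E/Z mixture, E drawn) | CCCCCCCCCCCCC/C=C/[C@@H]1C[C@H](CCO[Si](c2ccccc2)(c2ccccc2)C(C)(C)C)O[C@H](c2ccccc2)O1 | intermediate
13 | (2R,4R,6S)-4-pentadecyl-2-phenyl-6-[2-(tert-butyldiphenylsilyloxy)ethyl]-1,3-dioxane | CCCCCCCCCCCCCCC[C@@H]1C[C@H](CCO[Si](c2ccccc2)(c2ccccc2)C(C)(C)C)O[C@H](c2ccccc2)O1 | intermediate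
14 | 2-[(2R,4S,6R)-6-pentadecyl-2-phenyl-1,3-dioxan-4-yl]ethan-1-ol | CCCCCCCCCCCCCCC[C@@H]1C[C@H](CCO)O[C@H](c2ccccc2)O1 | intermediate
15 | 2-[(2R,4R,6R)-6-pentadecyl-2-phenyl-1,3-dioxan-4-yl]acetaldehyde | CCCCCCCCCCCCCCC[C@@H]1C[C@H](CC=O)O[C@H](c2ccccc2)O1 | intermediate
16 | (2S)-1-[(2R,4S,6R)-6-pentadecyl-2-phenyl-1,3-dioxan-4-yl]pent-4-en-2-yl diisopinocampheylborinate, (+)-α-pinene series (formed in the flask, not isolated) | CCCCCCCCCCCCCCC[C@@H]1C[C@H](C[C@H](CC=C)OB([C@@H]2C[C@@H]3C[C@H]([C@H]2C)C3(C)C)[C@@H]2C[C@@H]3C[C@H]([C@H]2C)C3(C)C)O[C@H](c2ccccc2)O1 | intermediate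
17 | (2S)-1-[(2R,4S,6R)-6-pentadecyl-2-phenyl-1,3-dioxan-4-yl]pent-4-en-2-ol | CCCCCCCCCCCCCCC[C@@H]1C[C@H](C[C@@H](O)CC=C)O[C@H](c2ccccc2)O1 | intermediate
18 | (2R,4R,6R)-4-[(2S)-2-(tert-butyldimethylsilyloxy)pent-4-enyl]-6-pentadecyl-2-phenyl-1,3-dioxane | CCCCCCCCCCCCCCC[C@@H]1C[C@H](C[C@@H](O[Si](C)(C)C(C)(C)C)CC=C)O[C@H](c2ccccc2)O1 | intermediate
19 | secondary ozonide of 18: 1,2,4-trioxolane at the former terminal alkene, mixture at the trioxolane carbon (formed in the flask, not isolated) | CCCCCCCCCCCCCCC[C@@H]1C[C@H](C[C@@H](O[Si](C)(C)C(C)(C)C)CC2OCOO2)O[C@H](c2ccccc2)O1 | intermediate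
20 | (3R)-3-(tert-butyldimethylsilyloxy)-4-[(2R,4R,6R)-6-pentadecyl-2-phenyl-1,3-dioxan-4-yl]butanal | CCCCCCCCCCCCCCC[C@@H]1C[C@H](C[C@@H](O[Si](C)(C)C(C)(C)C)CC=O)O[C@H](c2ccccc2)O1 | intermediate
21 | (4S,6S)-6-(tert-butyldimethylsilyloxy)-7-[(2R,4R,6R)-6-pentadecyl-2-phenyl-1,3-dioxan-4-yl]hept-1-en-4-yl diisopinocampheylborinate, (+)-α-pinene series (formed in the flask, not isolated) | CCCCCCCCCCCCCCC[C@@H]1C[C@H](C[C@@H](O[Si](C)(C)C(C)(C)C)C[C@H](CC=C)OB([C@@H]2C[C@@H]3C[C@H]([C@H]2C)C3(C)C)[C@@H]2C[C@@H]3C[C@H]([C@H]2C)C3(C)C)O[C@H](c2ccccc2)O1 | intermediate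
22 | (4S,6S)-6-(tert-butyldimethylsilyloxy)-7-[(2R,4R,6R)-6-pentadecyl-2-phenyl-1,3-dioxan-4-yl]hept-1-en-4-ol | CCCCCCCCCCCCCCC[C@@H]1C[C@H](C[C@@H](O[Si](C)(C)C(C)(C)C)C[C@@H](O)CC=C)O[C@H](c2ccccc2)O1 | intermediate
23 | (4S,6R)-6-(tert-butyldimethylsilyloxy)-7-[(2R,4R,6R)-6-pentadecyl-2-phenyl-1,3-dioxan-4-yl]hept-1-en-4-yl prop-2-enoate | CCCCCCCCCCCCCCC[C@@H]1C[C@H](C[C@@H](O[Si](C)(C)C(C)(C)C)C[C@H](CC=C)OC(=O)C=C)O[C@H](c2ccccc2)O1 | intermediate
24 | (6S)-6-[(2R)-2-(tert-butyldimethylsilyloxy)-3-[(2R,4R,6R)-6-pentadecyl-2-phenyl-1,3-dioxan-4-yl]propyl]-5,6-dihydro-2H-pyran-2-one | CCCCCCCCCCCCCCC[C@@H]1C[C@H](C[C@@H](O[Si](C)(C)C(C)(C)C)C[C@@H]2CC=CC(=O)O2)O[C@H](c2ccccc2)O1 | intermediate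
25 | (6S)-6-[(2R,4R,6R)-2,4,6-trihydroxyhenicosyl]-5,6-dihydro-2H-pyran-2-one (CNP0231118.1) | CCCCCCCCCCCCCCC[C@@H](O)C[C@@H](O)C[C@@H](O)C[C@@H]1CC=CC(=O)O1 | target

**Step count and risk**

Total step count: 16. Longest linear sequence: 16 steps (the route is fully linear from 1).

Steps most likely to fail:

1. Step 5 (key step). The equilibration may stall before both C11 epimers have drained into the cis acetal, or the allyl perrhenate may ionise and be diverted into cyclo-etherification or elimination. The fallback sets C11 by catalyst-controlled epoxidation instead of equilibration. It sets out from 7. Sharpless asymmetric epoxidation (Ti(OiPr)4, L-(+)-diethyl tartrate, t-BuOOH, 4 Å sieves, CH2Cl2, −20 °C) should give the epoxy diol [(2S,3S)-3-[(2S)-4-(tert-butyldiphenylsilyloxy)-2-hydroxybutyl]oxiran-2-yl]methanol F1. Selective iodination of the primary hydroxyl (iodine, PPh3, imidazole, THF, 0 °C) should give (2S)-4-(tert-butyldiphenylsilyloxy)-1-[(2S,3R)-3-(iodomethyl)oxiran-2-yl]butan-2-ol F2. Zinc-mediated reductive opening of the epoxy iodide (Zn, MeOH, reflux) should give the syn diol (3S,5S)-7-(tert-butyldiphenylsilyloxy)hept-1-ene-3,5-diol F3. Acid-catalysed acetalisation of F3 with 8 (camphorsulfonic acid, CH2Cl2) comes back to the route at 10.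

2. Step 6. Cross-metathesis may be sluggish at a vinyl group flanked by the acetal oxygen, with homodimerisation of 11 and double-bond migration competing. The fallback builds the C12=C13 bond by carbonyl olefination. It sets out from 10. Ozonolysis (O3, CH2Cl2, −78 °C; PPh3) should give (2S,4S,6S)-2-phenyl-6-[2-(tert-butyldiphenylsilyloxy)ethyl]-1,3-dioxane-4-carbaldehyde F4. Wittig olefination of F4 with the ylide from tetradecyltriphenylphosphonium bromide and NaN(SiMe3)2 (THF, −78 °C) should give (2S,4S,6S)-4-[(Z)-pentadec-1-enyl]-2-phenyl-6-[2-(tert-butyldiphenylsilyloxy)ethyl]-1,3-dioxane F5. Hydrogenation of F5 under the conditions of step 7 comes back to the route at 13.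

3. Step 10 (the same concern applies to step 13). Facial selectivity may erode when the reagent has to override the bias of the β-oxygenated aldehyde, and the aldehyde may suffer β-elimination. The fallback sets C7 by catalyst-controlled ketone hydrogenation instead of carbonyl addition. It sets out from 15. Roskamp homologation (ethyl diazoacetate, SnCl2 cat., CH2Cl2, rt) should give ethyl 3-oxo-4-[(2R,4R,6R)-6-pentadecyl-2-phenyl-1,3-dioxan-4-yl]butanoate F6. Noyori asymmetric hydrogenation (H2, RuCl2[(R)-BINAP], EtOH) should give ethyl (3R)-3-hydroxy-4-[(2R,4S,6R)-6-pentadecyl-2-phenyl-1,3-dioxan-4-yl]butanoate F7. Silylation (TBSCl, imidazole, DMF) should give ethyl (3R)-3-(tert-butyldimethylsilyloxy)-4-[(2R,4R,6R)-6-pentadecyl-2-phenyl-1,3-dioxan-4-yl]butanoate F8. Partial reduction of F8 with i-Bu2AlH (CH2Cl2, −78 °C) comes back to the route at 20, bypassing steps 10 to 12.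

Further compounds
F1 | step 5 | [(2S,3S)-3-[(2S)-4-(tert-butyldiphenylsilyloxy)-2-hydroxybutyl]oxiran-2-yl]methanol | OC[C@@H]1O[C@H]1C[C@@H](O)CCO[Si](c1ccccc1)(c1ccccc1)C(C)(C)C
F2 | step 5 | (2S)-4-(tert-butyldiphenylsilyloxy)-1-[(2S,3R)-3-(iodomethyl)oxiran-2-yl]butan-2-ol | IC[C@@H]1O[C@H]1C[C@@H](O)CCO[Si](c1ccccc1)(c1ccccc1)C(C)(C)C
F3 | step 5 | (3S,5S)-7-(tert-butyldiphenylsilyloxy)hept-1-ene-3,5-diol | C=C[C@@H](O)C[C@@H](O)CCO[Si](c1ccccc1)(c1ccccc1)C(C)(C)C
F4 | step 6 | (2S,4S,6S)-2-phenyl-6-[2-(tert-butyldiphenylsilyloxy)ethyl]-1,3-dioxane-4-carbaldehyde | O=C[C@@H]1C[C@H](CCO[Si](c2ccccc2)(c2ccccc2)C(C)(C)C)O[C@H](c2ccccc2)O1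
F5 | step 6 | (2S,4S,6S)-4-[(Z)-pentadec-1-enyl]-2-phenyl-6-[2-(tert-butyldiphenylsilyloxy)ethyl]-1,3-dioxane | CCCCCCCCCCCCC/C=C\[C@@H]1C[C@H](CCO[Si](c2ccccc2)(c2ccccc2)C(C)(C)C)O[C@H](c2ccccc2)O1
F6 | step 10 | ethyl 3-oxo-4-[(2R,4R,6R)-6-pentadecyl-2-phenyl-1,3-dioxan-4-yl]butanoate | CCCCCCCCCCCCCCC[C@@H]1C[C@H](CC(=O)CC(=O)OCC)O[C@H](c2ccccc2)O1
F7 | step 10 | ethyl (3R)-3-hydroxy-4-[(2R,4S,6R)-6-pentadecyl-2-phenyl-1,3-dioxan-4-yl]butanoate | CCCCCCCCCCCCCCC[C@@H]1C[C@H](C[C@@H](O)CC(=O)OCC)O[C@H](c2ccccc2)O1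
F8 | step 10 | ethyl (3R)-3-(tert-butyldimethylsilyloxy)-4-[(2R,4R,6R)-6-pentadecyl-2-phenyl-1,3-dioxan-4-yl]butanoate | CCCCCCCCCCCCCCC[C@@H]1C[C@H](C[C@@H](O[Si](C)(C)C(C)(C)C)CC(=O)OCC)O[C@H](c2ccccc2)O1
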